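**Strategy.** The route rests on cutting the C9–C10 bond of ring B (labdane numbering). C9 lies between C8, the later exocyclic methylene carbon, and C11, so it can serve as the α-carbon of a β-keto ester; this is the feature exploited. In one operation, anodically regenerated trivalent manganese makes the C9 radical, which closes ring B 6-endo onto C10 of a ring A C5=C10 olefin, sets the C10 quaternary centre and leaves a C5=C6 olefin. The precursor is an enantiopure ring A cyclohexene with silyl-protected C3 and C19 oxygens that carries the C6–C7–C8(=O)–C9–C11 keto ester chain at C5.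

Key step: step 10

Remark on the chemistry: the C3 and C19 oxygens are carried as two separate silyl ethers (TBS = tert-butyldimethylsilyl, TIPS = triisopropylsilyl) and not as a cyclic acetal, because a cis-fused 1,3-dioxane would hold ring A in the half-chair with the C3 oxygen axial and C19 pseudoequatorial, which turns the wrong face of C10 toward the chain.

Step 1
Reactants: 1 2-methylcyclohexane-1,3-dione; 2 (triisopropylsiloxy)methyl chloride
Product: 3 2-methyl-2-(TIPS-oxymethyl)cyclohexane-1,3-dione
Conditions: i-Pr2NEt, LiI, THF, 0 to 50 °C; 1 M HCl wash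
Reagents that add atoms: none
Why: C-alkylation of the dione enolate by an α-chloro ether should prevail because lithium ion pairing shields the enolate oxygens and iodide reverses the labile O-alkylation (an enol acetal, which the acid wash also returns to 1), so material funnels to the irreversible C–C bond; C4 is still prochiral.

Step 2
Reactants: 3 2-methyl-2-(TIPS-oxymethyl)cyclohexane-1,3-dione
Product: 4 (2R,3R)-3-hydroxy-2-methyl-2-(TIPS-oxymethyl)cyclohexan-1-one
Conditions: (S)-2-methyl-CBS-oxazaborolidine (20 mol %), BH3·SMe2 (0.6 equiv), THF, −40 °C; MeOH, aqueous work-up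
Reagents that add atoms: none
Why: Corey–Bakshi–Shibata reduction desymmetrises the dione, the catalyst treating the quaternary carbon as the large group to give the (3R) carbinol, while hydride enters anti to the bulky CH2OTIPS group so that the hydroxyl lands cis to it, which at the same time fixes quaternary C4 as R.

Step 3
Reactants: 4 (2R,3R)-3-hydroxy-2-methyl-2-(TIPS-oxymethyl)cyclohexan-1-one
Product: 5 (2R,3R)-3-(TBS-oxy)-2-methyl-2-(TIPS-oxymethyl)cyclohexan-1-one
Conditions: TBSOTf, 2,6-lutidine, CH2Cl2, −78 to 0 °C
Reagents that add atoms: tert-butyldimethylsilyl trifluoromethanesulfonate, CC(C)(C)[Si](C)(C)OS(=O)(=O)C(F)(F)F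
Why: Silylation of the hindered secondary alcohol with a silyl triflate and a non-nucleophilic base masks the β-hydroxy ketone against retro-aldol cleavage in the enolate steps that follow.

Step 4
Reactants: 5 (2R,3R)-3-(TBS-oxy)-2-methyl-2-(TIPS-oxymethyl)cyclohexan-1-one
Product: 7 (2R,3R,6RS)-3-(TBS-oxy)-2,6-dimethyl-2-(TIPS-oxymethyl)cyclohexan-1-one, via lithium enolate 6 (not isolated)
Conditions: LiN(i-Pr)2, THF, −78 °C; MeI, −78 to −20 °C
Reagents that add atoms: iodomethane, CI
Why: Kinetic enolate alkylation can occur only at C10 because C4 is quaternary, and the C10 epimer mixture is of no consequence since this carbon becomes sp2 in step 5.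

Step 5
Reactants: 7 (2R,3R,6RS)-3-(TBS-oxy)-2,6-dimethyl-2-(TIPS-oxymethyl)cyclohexan-1-one
Product: 9 ring A enol triflate (C5=C10 olefin, OTf on C5), via potassium enolate 8 (not isolated)
Conditions: KN(SiMe3)2, THF, −78 to 0 °C; PhNTf2, 0 °C to rt
Reagents that add atoms: N-phenylbis(trifluoromethanesulfonimide), O=S(=O)(N(c1ccccc1)S(=O)(=O)C(F)(F)F)C(F)(F)F
Why: Enol triflate formation by O-sulfonylation of the only enolate the ketone can form (toward C10) should give the tetrasubstituted C5=C10 olefin as a single regioisomer.

Step 6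
Reactants: 9 ring A enol triflate
Product: 10 ring A methyl ester (C6 as CO2Me on C5)
Conditions: Pd(OAc)2 (5 mol %), dppf, CO (1 atm), MeOH, Et3N, DMF, 70 °C
Reagents that add atoms: carbon monoxide, [C-]#[O+]; methanol, CO
Why: Palladium-catalysed alkoxycarbonylation of the vinyl triflate (oxidative addition to zerovalent palladium, CO insertion, methanolysis) installs C6, the small CO ligand tolerating the crowded 2,6,6-trisubstituted cyclohexenyl palladium species.

Step 7
Reactants: 10 ring A methyl ester
Product: 11 ring A allylic alcohol (C6 as CH2OH)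
Conditions: i-Bu2AlH (2.5 equiv), CH2Cl2, −78 to 0 °C; aq. KNa tartrate
Reagents that add atoms: none
Why: Hydride reduction of the conjugated ester by two 1,2-additions should give the allylic alcohol without touching the tetrasubstituted olefin or the silyl ethers.

Step 8
Reactants: 11 ring A allylic alcohol
Product: 12 ring A allylic bromide (C6 as CH2Br)
Conditions: PPh3, CBr4, CH2Cl2, 0 °C; used crude
Reagents that add atoms: carbon tetrabromide, BrC(Br)(Br)Br
Why: The Appel reaction displaces the oxyphosphonium by SN2 under neutral conditions, so the primary allylic bromide should form without transposition or silyl loss.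

Step 9
Reactants: 12 ring A allylic bromide; 13 methyl acetoacetate
Product: 15 cyclisation precursor (ring A olefin with the C6–C11 β-keto ester chain), via acetoacetate dianion 14 (not isolated)
Conditions: 13, NaH, THF, 0 °C; n-BuLi, 0 °C; 12, 0 °C to rt; 1 M HCl
Reagents that add atoms: none
Why: In this acetoacetate dianion γ-alkylation the terminal carbanion is the more reactive site and displaces the primary allylic bromide (SN2), forming the C6–C7 bond and leaving the β-keto ester intact.

Step 10
Reactants: 15 cyclisation precursor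
Product: 18 5-ene 8-keto C11 methyl ester (ring B closed), via C9 radical 16 (not isolated), via C5 radical 17 (not isolated)
Conditions: Mn(OAc)2·4H2O (20 mol %), Cu(OAc)2·H2O (20 mol %), KOAc, AcOH–EtOAc (1:4), graphite anode, Pt cathode, undivided cell, constant current (about 2.2 F/mol), 40 °C
Reagents that add atoms: none
Why: Anodically formed trivalent manganese (from Mn(OAc)2) enolises and oxidises the β-keto ester to the electrophilic C9 radical, which adds to C10 of the electron-rich C5=C10 olefin; divalent copper then oxidises the tertiary C5 radical (organocopper, β-hydride loss) to the C5=C6 olefin, the only one possible since C4 and C10 bear no hydrogen. The closest known reaction is the Mn(OAc)3/Cu(OAc)2 oxidative free-radical cyclisation of unsaturated β-keto esters, here run with both metals catalytic and the anode as terminal oxidant. Ring B closes 6-endo-trig (C9 to C10); 5-exo attack at C5 would build a spiro centre beside quaternary C4, and a ketone inside the forming ring also favours the endo mode. C10 is set by ring A: with the C3 silyloxy group equatorial in a chair-like ring A, the cis CH2OTIPS group is axial at C4 and the chain should reach C10 from the opposite face, so that C20 ends syn to C19. C9 is set thermodynamically, the enolisable β-keto ester settling with the ester equatorial. The step needs endo regioselectivity, facial selectivity at C10 and a single elimination direction, secured in turn by the substitution at C5, the ring A conformation and the absence of hydrogen at C4 and C10.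

Step 11
Reactants: 18 5-ene 8-keto C11 methyl ester
Product: 19 saturated trans-fused 8-keto C11 methyl ester
Conditions: H2 (30 bar), 10 % Pd/C, EtOAc, 40 °C
Reagents that add atoms: none
Why: Heterogeneous hydrogenation should add H2 to the C5=C6 face opposite the axial C20 methyl and the axial C19 group, as with 4,4,10-trisubstituted octal-5-enes, which sets C5 with H5 anti to C20 (trans ring fusion).

Step 12
Reactants: 19 saturated trans-fused 8-keto C11 methyl ester
Product: 20 8(17)-methylene C11 methyl ester
Conditions: Zn, CH2Br2, TiCl4, THF–CH2Cl2 (reagent pre-formed), 0 °C to rt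
Reagents that add atoms: dibromomethane, BrCBr
Why: Takai–Lombardo methylenation uses a non-basic gem-dimetallic reagent that attacks the ketone but neither the ester nor the acidic C9–H, so the β,γ-unsaturated ester should form with C9 still equatorial.

Step 13
Reactants: 20 8(17)-methylene C11 methyl ester
Product: 21 C11 primary alcohol
Conditions: LiAlH4, Et2O, 0 °C; aq. NaOH work-up
Reagents that add atoms: none
Why: Hydride reduction of the ester gives the primary alcohol, the isolated 1,1-disubstituted olefin and the silyl ethers being inert to LiAlH4.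

Step 14
Reactants: 21 C11 primary alcohol
Product: 22 C11 aldehyde
Conditions: Dess–Martin periodinane, NaHCO3, CH2Cl2, 0 °C to rt; used at once
Reagents that add atoms: none
Why: Dess–Martin oxidation under bicarbonate buffer works without acid or base, so C9 should not epimerise and the olefin should not move into conjugation.

Step 15
Reactants: 23 2-(bromomethyl)acrylic acid; 24 allyl alcohol
Product: 25 allyl 2-(bromomethyl)acrylate
Conditions: H2SO4 (cat.), cyclohexane, reflux, Dean–Stark trap
Reagents that add atoms: none
Why: Fischer esterification driven by azeotropic removal of water keeps the medium acidic, under which the allylic bromide is stable (base would start SN2' displacement).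

Step 16
Reactants: 22 C11 aldehyde; 25 allyl 2-(bromomethyl)acrylate
Product: 26 (11R)-hydroxy allyl acrylate (C11–C12 bond formed)
Conditions: In (powder), THF–H2O (3:1), rt
Reagents that add atoms: none
Why: In this Barbier-type 2-(alkoxycarbonyl)allylation the allylmetal formed from 25 adds through its γ-carbon in a neutral aqueous medium, and the Felkin–Anh transition state (quaternary C10 anti to the nucleophile, which passes over H9 and not over C8) should give the (11R) carbinol.

Step 17
Reactants: 26 (11R)-hydroxy allyl acrylate
Product: 27 bis-silyl ether of the target (butenolide closed)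
Conditions: second-generation Grubbs catalyst (5 mol %), CH2Cl2, 40 °C
Reagents that add atoms: none
Why: Ring-closing metathesis joins the allyl ester olefin to the 1,1-disubstituted acrylate olefin and closes the five-membered α-substituted butenolide (C13=C14), while the hindered C8 methylene cannot compete because it would have to form a tetrasubstituted olefin.

Step 18
Reactants: 27 bis-silyl ether of the target
Product: 28 14-deoxy-11-hydroxyandrographolide
Conditions: HF·pyridine, pyridine, THF, 0 °C to rt
Reagents that add atoms: none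
Why: Fluoride-mediated cleavage of both silyl ethers with buffered HF·pyridine avoids base, which would open or isomerise the butenolide, and strong acid, which would isomerise the exocyclic olefin.

**Compound list**

1 | 2-methylcyclohexane-1,3-dione | CC1C(=O)CCCC1=O | starting material
2 | (triisopropylsiloxy)methyl chloride | ClCO[Si](C(C)C)(C(C)C)C(C)C | starting material
3 | 2-methyl-2-{[(triisopropylsilyl)oxy]methyl}cyclohexane-1,3-dione | CC1(CO[Si](C(C)C)(C(C)C)C(C)C)C(=O)CCCC1=O | intermediate
4 | (2R,3R)-3-hydroxy-2-methyl-2-{[(triisopropylsilyl)oxy]methyl}cyclohexan-1-one (OH cis to CH2OTIPS) | O=C1CCC[C@@H](O)[C@@]1(C)CO[Si](C(C)C)(C(C)C)C(C)C | intermediate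
5 | (2R,3R)-3-[(tert-butyldimethylsilyl)oxy]-2-methyl-2-{[(triisopropylsilyl)oxy]methyl}cyclohexan-1-one | O=C1CCC[C@@H](O[Si](C)(C)C(C)(C)C)[C@@]1(C)CO[Si](C(C)C)(C(C)C)C(C)C | intermediate
6 | lithium enolate of 5 (enolate toward labdane C10) | [Li+].[O-]C1=CCC[C@@H](O[Si](C)(C)C(C)(C)C)[C@@]1(C)CO[Si](C(C)C)(C(C)C)C(C)C | intermediate
7 | (2R,3R,6RS)-3-[(tert-butyldimethylsilyl)oxy]-2,6-dimethyl-2-{[(triisopropylsilyl)oxy]methyl}cyclohexan-1-one | O=C1C(C)CC[C@@H](O[Si](C)(C)C(C)(C)C)[C@@]1(C)CO[Si](C(C)C)(C(C)C)C(C)C | intermediate
8 | potassium enolate of 7 (tetrasubstituted) | [K+].[O-]C1=C(C)CC[C@@H](O[Si](C)(C)C(C)(C)C)[C@@]1(C)CO[Si](C(C)C)(C(C)C)C(C)C | intermediate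
9 | (5R,6R)-5-[(tert-butyldimethylsilyl)oxy]-2,6-dimethyl-6-{[(triisopropylsilyl)oxy]methyl}cyclohex-1-en-1-yl trifluoromethanesulfonate | FC(F)(F)S(=O)(=O)OC1=C(C)CC[C@@H](O[Si](C)(C)C(C)(C)C)[C@@]1(C)CO[Si](C(C)C)(C(C)C)C(C)C | intermediate
10 | methyl (5R,6R)-5-[(tert-butyldimethylsilyl)oxy]-2,6-dimethyl-6-{[(triisopropylsilyl)oxy]methyl}cyclohex-1-ene-1-carboxylate | COC(=O)C1=C(C)CC[C@@H](O[Si](C)(C)C(C)(C)C)[C@@]1(C)CO[Si](C(C)C)(C(C)C)C(C)C | intermediate
11 | [(5R,6R)-5-[(tert-butyldimethylsilyl)oxy]-2,6-dimethyl-6-{[(triisopropylsilyl)oxy]methyl}cyclohex-1-en-1-yl]methanol | OCC1=C(C)CC[C@@H](O[Si](C)(C)C(C)(C)C)[C@@]1(C)CO[Si](C(C)C)(C(C)C)C(C)C | intermediate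
12 | (5R,6R)-1-(bromomethyl)-5-[(tert-butyldimethylsilyl)oxy]-2,6-dimethyl-6-{[(triisopropylsilyl)oxy]methyl}cyclohex-1-ene | BrCC1=C(C)CC[C@@H](O[Si](C)(C)C(C)(C)C)[C@@]1(C)CO[Si](C(C)C)(C(C)C)C(C)C | intermediate
13 | methyl acetoacetate | COC(=O)CC(C)=O | starting material
14 | methyl acetoacetate dianion (lithium sodium dienolate) | [Li+].[Na+].C=C([O-])C=C([O-])OC | intermediate
15 | methyl 5-[(5R,6R)-5-[(tert-butyldimethylsilyl)oxy]-2,6-dimethyl-6-{[(triisopropylsilyl)oxy]methyl}cyclohex-1-en-1-yl]-3-oxopentanoate (cyclisation precursor) | COC(=O)CC(=O)CCC1=C(C)CC[C@@H](O[Si](C)(C)C(C)(C)C)[C@@]1(C)CO[Si](C(C)C)(C(C)C)C(C)C | intermediate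
16 | C9 radical of 15 (α-carbon of the β-keto ester) | COC(=O)[CH]C(=O)CCC1=C(C)CC[C@@H](O[Si](C)(C)C(C)(C)C)[C@@]1(C)CO[Si](C(C)C)(C(C)C)C(C)C | intermediate
17 | bicyclic tertiary C5 radical formed by C9–C10 bonding (C9 not yet settled) | O=C1CC[C]2[C@](C)(CO[Si](C(C)C)(C(C)C)C(C)C)[C@H](O[Si](C)(C)C(C)(C)C)CC[C@@]2(C)C1C(=O)OC | intermediate
18 | methyl 6-(TBS-oxy)-5,8a-dimethyl-2-oxo-5-(TIPS-oxymethyl)-1,2,3,5,6,7,8,8a-octahydronaphthalene-1-carboxylate; labdane C5=C6 olefin, C8 ketone, C9 ester equatorial; 8a-methyl (C20), CH2OTIPS (C19), OTBS (C3) and the ester on one face | O=C1CC=C2[C@](C)(CO[Si](C(C)C)(C(C)C)C(C)C)[C@H](O[Si](C)(C)C(C)(C)C)CC[C@@]2(C)[C@@H]1C(=O)OC | intermediate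
19 | methyl 6-(TBS-oxy)-5,8a-dimethyl-2-oxo-5-(TIPS-oxymethyl)decahydronaphthalene-1-carboxylate; trans ring fusion (H5 anti to C20), other centres as in 18 | O=C1CC[C@@H]2[C@](C)(CO[Si](C(C)C)(C(C)C)C(C)C)[C@H](O[Si](C)(C)C(C)(C)C)CC[C@@]2(C)[C@@H]1C(=O)OC | intermediate
20 | methyl 6-(TBS-oxy)-5,8a-dimethyl-2-methylidene-5-(TIPS-oxymethyl)decahydronaphthalene-1-carboxylate; configuration as in 19 | C=C1CC[C@@H]2[C@](C)(CO[Si](C(C)C)(C(C)C)C(C)C)[C@H](O[Si](C)(C)C(C)(C)C)CC[C@@]2(C)[C@@H]1C(=O)OC | intermediate
21 | [6-(TBS-oxy)-5,8a-dimethyl-2-methylidene-5-(TIPS-oxymethyl)decahydronaphthalen-1-yl]methanol; configuration as in 19 | C=C1CC[C@@H]2[C@](C)(CO[Si](C(C)C)(C(C)C)C(C)C)[C@H](O[Si](C)(C)C(C)(C)C)CC[C@@]2(C)[C@@H]1CO | intermediate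
22 | 6-(TBS-oxy)-5,8a-dimethyl-2-methylidene-5-(TIPS-oxymethyl)decahydronaphthalene-1-carbaldehyde; configuration as in 19 | C=C1CC[C@@H]2[C@](C)(CO[Si](C(C)C)(C(C)C)C(C)C)[C@H](O[Si](C)(C)C(C)(C)C)CC[C@@]2(C)[C@@H]1C=O | intermediate
23 | 2-(bromomethyl)acrylic acid | OC(=O)C(=C)CBr | starting material
24 | allyl alcohol | OCC=C | starting material
25 | allyl 2-(bromomethyl)acrylate | C=CCOC(=O)C(=C)CBr | intermediate
26 | prop-2-en-1-yl (4R)-4-hydroxy-2-methylidene-4-[decalin unit of 22]butanoate (labdane 11R) | C=C1CC[C@@H]2[C@](C)(CO[Si](C(C)C)(C(C)C)C(C)C)[C@H](O[Si](C)(C)C(C)(C)C)CC[C@@]2(C)[C@@H]1[C@H](O)CC(=C)C(=O)OCC=C | intermediate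
27 | 3-O-TBS-19-O-TIPS-14-deoxy-11-hydroxyandrographolide: 3-[(2R)-2-hydroxy-2-(decalin unit of 22)ethyl]furan-2(5H)-one | C=C1CC[C@@H]2[C@](C)(CO[Si](C(C)C)(C(C)C)C(C)C)[C@H](O[Si](C)(C)C(C)(C)C)CC[C@@]2(C)[C@@H]1[C@H](O)CC1=CCOC1=O | intermediate
28 | 14-deoxy-11-hydroxyandrographolide (labdane numbering 3R,4R,5S,9R,10R,11R) | C=C1CC[C@@H]2[C@](C)(CO)[C@H](O)CC[C@@]2(C)[C@@H]1[C@H](O)CC1=CCOC1=O | target

**Step count.** Total: 18 steps. Longest linear sequence: 17 steps (steps 1 to 14 and 16 to 18); step 15 prepares fragment 25.

**Steps most likely to fail**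

Step 10 (key step). The chain may reach C10 from the face syn to C19 about as often as from the anti face, because the preference of ring A for the chair with the C3 silyloxy group equatorial is small. Addition to the tetrasubstituted olefin may also be slow enough for the C9 radical to be oxidised further or to dimerise, and AcOH may strip a silyl ether. Fallback: close ring B by the known acid-promoted cation–olefin cyclisation of β-keto esters tethered to a 2,6,6-trisubstituted cyclohexene. With SnCl4 in CH2Cl2 at −20 to 0 °C, 15 should be protonated at C5 and the tin-bound enol should attack the C10 cation through a product-like chair–chair transition state, giving the saturated trans-fused keto ester 19 directly. The fallback sets out from 15 and comes back at 19, so step 11 is not needed; it makes no new compound (F0).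

Step 1. Alkylation may take place on the enolate oxygen instead of carbon (hard α-chloro ether, hindered C2), so that mostly enol acetal forms and only 1 is recovered on work-up. Fallback: alkylate a carbon-only nucleophile under Lewis acid catalysis. Compound 1 is silylated with Me3SiCl and Et3N to 2-methyl-3-(trimethylsilyloxy)cyclohex-2-en-1-one F1, which is treated with 2 and catalytic ZnBr2 in CH2Cl2 (Mukaiyama-type SN1 alkylation at C2 of the vinylogous silyl ester) to give 3. The fallback sets out from 1 and comes back at 3.

Step 16. Facial discrimination at the aldehyde may be weak under substrate control; the new hydroxyl may also cyclise onto the acrylate ester with loss of allyl alcohol, or the C8 olefin may migrate into conjugation before addition. Fallback: set C11 by reagent-controlled ketone reduction instead of by addition. The epimer mixture 26 is oxidised with Dess–Martin periodinane to the C11 ketone F2, which is reduced with (S)-2-methyl-CBS-oxazaborolidine and catecholborane at −78 °C (C9 as the large group) to (11R)-26. The fallback sets out from 26 and comes back at 26.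

**Further compounds**

F0 | step 10 | none | none
F1 | step 1 | 2-methyl-3-(trimethylsilyloxy)cyclohex-2-en-1-one | CC1=C(O[Si](C)(C)C)CCCC1=O
F2 | step 16 | C11 ketone of 26: prop-2-en-1-yl 2-methylidene-4-oxo-4-[decalin unit of 22]butanoate | C=C1CC[C@@H]2[C@](C)(CO[Si](C(C)C)(C(C)C)C(C)C)[C@H](O[Si](C)(C)C(C)(C)C)CC[C@@]2(C)[C@@H]1C(=O)CC(=C)C(=O)OCC=C
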